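Time is the thing to watch: through the 1.0 min of feed and the minutes after it, reagent enters substrate and then enters the single product, and each new flask is read at 15 min.

in all of them: substrate 10 mM

| flask | reagent | remark | time |
|---|---|---|---|
| ash | 1.9 equiv (fed, over 1.0 min) | run made earlier |  |
| oak | 3.7 equiv (fed, over 1.0 min) | run made earlier |  |
| Wednesday's | 1.50 equiv (fed, over 1.0 min) |  | 15 min |
| Tuesday's | 2.00 equiv (fed, over 1.0 min) |  | 15 min |
| Saturday's | 3.00 equiv (fed, over 1.0 min) |  | 15 min |

| run | time / min | bis adduct / % | single product / % |
|---|---|---|---|
| ash | 0.667 | 14.9 | 31.2 |
| ash | 1.33 | 48.2 | 34.4 |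
| ash | 3.00 | 72.2 | 20.7 |
| ash | 8.00 | 85.3 | 9.4 |
| oak | 2.00 | 93.1 | 3.6 |
| oak | 4.00 | 96.2 | 0 |
| oak | 6.00 | 95.8 | 0 |
| oak | 8.00 | 95.6 | 0 |

(scatter of a reading: 0.5 percentage points)

* bis adduct at the end, in percent of the substrate charged, for each flask in turn (Wednesday's, Tuesday's, Saturday's)



Here is the run in slow motion, on my own reckoning from the earlier readings.

1. First instants: at 0.667 min, with the feed still running, the ash run holds 31.2% single product, more than its 14.9% bis adduct, so you see the first addition ahead.

2. Middle: at 3.00 min, after the feed, the ash run reads 72.2% bis adduct against 20.7% single product, so the second addition is still going on.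

3. End: the oak run levels off at 96.2% bis adduct with 0% single product, which I read as the share of substrate that reaches an adduct. The ash run at 8.00 min holds less in its two adducts, 94.7%, so that share may fall as the charge falls.

4. Rule: every adduct holds one reagent and the bis adduct a second, so where reagent is the limiting reagent, you get bis adduct from the equivalents taken minus the adduct share. On Wednesday's flask, with the oak share, this bis budget is 53.8%, and that is my estimate, which counts the charge as taken up and the oak share as holding there. On Tuesday's flask the same sum gives 104%, above the oak share, so I expect bis adduct there to approach that plateau.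

The forecast gives 55%, 92.5% and 95.5%, its first point standing higher than my budget, and of that flask it says “Reagent is exhausted well before” 15 min.

The flasks give 60.9%, 92.7% and 95.6%.

    substrate ⇌ dormant form (K = 0.730, k = 0.0123 min⁻¹)
    reagent + single product → bis adduct + released group (k = 118 M⁻¹ min⁻¹)
    2 substrate → self-condensation product (k = 5.84 M⁻¹ min⁻¹)
    substrate + reagent → single product + released group (k = 221 M⁻¹ min⁻¹)
    reagent + other mono adduct → bis adduct + released group (k = 907 M⁻¹ min⁻¹)
    substrate + reagent → other mono adduct + released group (k = 84.4 M⁻¹ min⁻¹)

Wednesday's bis adduct stands 7.1 percentage points above the budget, with reagent down to 0.0151% of its charge. Substrate, self-condensation product and dormant form leave an adduct share of 89.1%, and the budget with that share is 60.9%. On Tuesday's flask, the released group shows reagent taken at 187% of the substrate charged and the share is 94.3%, so the budget is 92.7%. The main reason for that bis adduct is reagent adding to the single product: without this step, Tuesday's flask falls from 92.7% to 26.1%.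

The data are simulated for an exercise.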